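Ring numbering: C1 carries the side chain (stereocentre C7), C6 the hydroxyl, C4 the methyl and C3 the biaryl bond. Because C3 lies between C2–H and the methyl-bearing C4 in both rings, the four-carbon chain C2–C3–C3'–C2' across the biaryl bond is a succinaldehyde unit and each C4–C5–C6(O)–C1–C7 segment an alkynone from (S)-citronellal. The route therefore rests on cutting C3–C4 and C1=C2 in both rings at once. One operation, a twofold Michael addition of 1,4-bis(trimethylsilyloxy)buta-1,3-diene to two molecules of (S)-6,10-dimethylundec-9-en-2-yn-4-one followed by aldol condensation and tautomerisation, builds both arenes and four C–C bonds; the two stereocentres arrive unchanged from the chiral pool.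

Key step: step 5

Remark (chemistry): the bis(silyl enol ether) is drawn as the 1E,3E isomer, but its enol ether geometry is erased in the key step, so a mixture of geometrical isomers is assumed to serve equally well.
Remark (chemistry): 2,5-dimethoxytetrahydrofuran is taken as the shelf-stable source of succinaldehyde, which does not keep. Commercial (S)-citronellal of high enantiomeric purity is assumed, since any (R)-antipode would surface as the (R,S)-diastereomer of the target.

Step 1
Reactants: 1 (S)-citronellal, (3S)-3,7-dimethyloct-6-enal; 2 1-propynylmagnesium bromide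
Product: 3 (4RS,6S)-6,10-dimethylundec-9-en-2-yn-4-ol
Conditions: THF, −78 → 0 °C; then sat. aq. NH4Cl
Reagents that add atoms: none
Why: Grignard 1,2-addition of the alkynyl nucleophile to the unhindered aldehyde should be fast at low temperature; the new carbinol centre forms without control but is erased in step 2, and the existing stereocentre is β to the carbonyl and untouched.

Step 2
Reactants: 3 (4RS,6S)-6,10-dimethylundec-9-en-2-yn-4-ol
Product: 4 (S)-6,10-dimethylundec-9-en-2-yn-4-one
Conditions: Dess–Martin periodinane, CH2Cl2, 0 °C → rt
Reagents that add atoms: none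
Why: Dess–Martin oxidation of a secondary propargylic alcohol to the conjugated ynone is mild and should leave the trisubstituted alkene and the non-enolisable β-stereocentre intact.

Step 3
Reactants: 5 2,5-dimethoxytetrahydrofuran (cis/trans mixture)
Product: 6 succinaldehyde (butanedial)
Conditions: H2O, 90 °C; then toluene azeotrope, distillation under reduced pressure
Reagents that add atoms: water, O
Why: Acetal hydrolysis of the cyclic bis-acetal in hot water should release the dialdehyde, which is freed from methanol and water by distillation and used at once.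

Step 4
Reactants: 6 succinaldehyde
Product: 7 (1E,3E)-1,4-bis(trimethylsilyloxy)buta-1,3-diene
Conditions: Me3SiCl, NaI, Et3N, MeCN, 0 °C → rt; pentane extraction, distillation
Reagents that add atoms: chlorotrimethylsilane, C[Si](C)(C)Cl
Why: Silyl enol ether formation by soft enolisation (Me3SiI made in situ, tertiary amine) should O-silylate both aldehydes faster than they self-condense; the enol ether geometry is of no consequence.

Step 5
Reactants: 4 (S)-6,10-dimethylundec-9-en-2-yn-4-one (two molecules); 7 (1E,3E)-1,4-bis(trimethylsilyloxy)buta-1,3-diene
Product: 11 2,2'-dimethyl-5,5'-bis[(2S)-6-methylhept-5-en-2-yl]-[1,1'-biphenyl]-4,4'-diol, via bis(silyl dienol ether) adduct 8 (not isolated), via tetracarbonyl bis-Michael adduct 9 (not isolated), via bis(cyclohexa-2,5-dienone) 10 (not isolated)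
Conditions: 4 (2.2 equiv), Bu4N[Ph3SiF2] (10 mol %), THF, −78 → 0 °C; then MeOH, 1,8-diazabicyclo[5.4.0]undec-7-ene (DBU, 30 mol %), 50 °C, argon
Reagents that add atoms: none
Why: Proposed new method: catalytic fluoride removes one Me3Si group from 7 to give an ammonium dienolate whose α-carbon C3 adds to the alkyne β-carbon C4 of 4; the allenolate is quenched by the now doubly activated C3–H, the resulting 2-ene-1,5-dicarbonyl anion takes a silyl group from fresh 7 (chain transfer), and the second enol ether terminus repeats the sequence to forge C3'–C4', giving 8 without a free aldehyde ever being present. Methanol and DBU then unmask 9, the C3 (C3') anion lets the C4=C5 (C4'=C5') geometry equilibrate, and in each arm the C1 ketone enolate attacks the neighbouring aldehyde C2 in a 6-(enolendo)-exo-trig aldol addition; loss of water gives bis(cyclohexa-2,5-dienone) 10, whose C3–H and C3'–H shift to oxygen to give bisphenol 11 irreversibly. The closest known reaction types are the Lewis-base-catalysed Mukaiyama–Michael addition of enol silanes, the base-mediated Michael/aldol [3+3] benzannulation of alkynones with C–H acidic carbonyl compounds, and the hydroxide-induced recyclisation of 2-ene-1,5-diones (pyrylium pseudo-bases) to phenols. No lasting stereocentre is made: the sp3 centres at C1, C2 and C3 are transient, the biaryl axis with only two ortho methyl groups is not configurationally stable, and C7, being β to the ketone, cannot enolise and keeps the citronellal configuration. The step needs C-attack at the internal dienolate carbon, conjugate rather than carbonyl addition to 4, and ring closure from C1 onto C2; the first is favoured because the other terminus carries OSiMe3, the second because 1,2-addition of a free enolate is reversible, and the third because C1-to-C2 is the only six-membered pairing within an arm (the C4-methyl or C5 would give a four-membered ring) while cross-arm five- or seven-membered aldolisations are reversible and cannot aromatise. A Lewis-base trigger is chosen over a Lewis acid so that the trisubstituted alkenes and the citronellal-type keto-olefin (prone to carbonyl-ene closure) are left alone and no 1,4-dialdehyde meets acid, which would close it to a furan.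

Compound list
1 | (S)-citronellal, (3S)-3,7-dimethyloct-6-enal | CC(C)=CCC[C@H](C)CC=O | starting material
2 | 1-propynylmagnesium bromide | CC#C[Mg]Br | starting material
3 | (4RS,6S)-6,10-dimethylundec-9-en-2-yn-4-ol (both C4 epimers) | CC(C)=CCC[C@H](C)CC(O)C#CC | intermediate
4 | (S)-6,10-dimethylundec-9-en-2-yn-4-one | CC(C)=CCC[C@H](C)CC(=O)C#CC | intermediate
5 | 2,5-dimethoxytetrahydrofuran (cis/trans mixture) | COC1CCC(OC)O1 | starting material
6 | succinaldehyde (butanedial) | O=CCCC=O | intermediate
7 | (1E,3E)-1,4-bis(trimethylsilyloxy)buta-1,3-diene | C[Si](C)(C)O/C=C/C=C/O[Si](C)(C)C | intermediate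
8 | 2,3-bis[(6S)-6,10-dimethyl-4-oxoundeca-2,9-dien-2-yl]-1,4-bis(trimethylsilyloxy)buta-1,3-diene (alkene geometries not defined; not isolated) | C[Si](C)(C)OC=C(C(C)=CC(=O)C[C@@H](C)CCC=C(C)C)C(=CO[Si](C)(C)C)C(C)=CC(=O)C[C@@H](C)CCC=C(C)C | intermediate
9 | 2,3-bis[(6S)-6,10-dimethyl-4-oxoundeca-2,9-dien-2-yl]butanedial (C2/C3 diastereomers and E/Z isomers; not isolated) | O=CC(C(C)=CC(=O)C[C@@H](C)CCC=C(C)C)C(C=O)C(C)=CC(=O)C[C@@H](C)CCC=C(C)C | intermediate
10 | 2,2'-dimethyl-5,5'-bis[(2S)-6-methylhept-5-en-2-yl]-[1,1'-bi(cyclohexane)]-2,2',5,5'-tetraene-4,4'-dione (C1/C1' epimers; not isolated) | O=C1C=C(C)C(C2C=C([C@@H](C)CCC=C(C)C)C(=O)C=C2C)C=C1[C@@H](C)CCC=C(C)C | intermediate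
11 | 2,2'-dimethyl-5,5'-bis[(2S)-6-methylhept-5-en-2-yl]-[1,1'-biphenyl]-4,4'-diol (CNP0163343.1) | CC(C)=CCC[C@H](C)c1cc(-c2cc([C@@H](C)CCC=C(C)C)c(O)cc2C)c(C)cc1O | target

Total step count: 5
Longest linear sequence: 3 steps (1 → 3 → 4 → 11, or 5 → 6 → 7 → 11)

Steps most likely to fail

Step 5 (proposed new method). What may go wrong:
- The free dienolate may be lost to O-attack or to anionic oligomerisation of the ynone instead of forming C3–C4.
- Silyl chain transfer may stall.
- The second addition at the congested C3' site may stop after one arm.
- In the base phase, cross-arm or intermolecular aldolisation may outrun the six-membered closure.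

Fallback (known reaction types only), setting out from 4 and coming back at 11: the rings are made one at a time and joined by cross-coupling. Copper-mediated conjugate addition of (1,3-dioxolan-2-ylmethyl)magnesium bromide to 4 (CuBr·SMe2, Me3SiCl, THF, −78 °C) should give the enone acetal (6S)-1-(1,3-dioxolan-2-yl)-2,6,10-trimethylundeca-2,9-dien-4-one F1 as an E/Z mixture. Aqueous HCl in THF should unmask the keto-aldehyde (7S)-3,7,11-trimethyl-5-oxododeca-3,10-dienal F2, which is not isolated but treated with NaOH in MeOH. There the enone geometry equilibrates through the dienolate, and Robinson-type aldol condensation with aromatisation (the way 2-ene-1,5-diones from pyrylium salts give phenols) should deliver (S)-curcuphenol, 5-methyl-2-[(2S)-6-methylhept-5-en-2-yl]phenol F3. para-Selective iodination with I2/morpholine, which should attack the phenol far faster than the isolated alkene, should give 4-iodo-5-methyl-2-[(2S)-6-methylhept-5-en-2-yl]phenol F4. A one-pot Miyaura borylation/Suzuki homocoupling (bis(pinacolato)diboron 0.5 equiv, PdCl2(dppf) with dppf = 1,1'-bis(diphenylphosphino)ferrocene, K3PO4, dioxane/H2O, 90 °C) passes through the pinacol boronate 5-methyl-2-[(2S)-6-methylhept-5-en-2-yl]-4-(4,4,5,5-tetramethyl-1,3,2-dioxaborolan-2-yl)phenol F5 and should join two halves at C3–C3' to give 11.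

Step 4. What may go wrong: aldol self-condensation of the dialdehyde may outrun the second O-silylation, and the trimethylsilyl enol ethers may hydrolyse during isolation, so that only distillation of a crude, partly oligomeric mixture is possible.

Fallback, setting out from 6 and coming back at 9: the silyl group and the isolation logic are changed. Et3SiOTf/Et3N (CH2Cl2, −78 → 0 °C) should convert 6 into the sturdier (1E,3E)-1,4-bis(triethylsilyloxy)buta-1,3-diene F6, which should survive aqueous work-up and chromatography on base-washed silica and can therefore be purified. Under the step 5 conditions it should give the triethylsilyl analogue of 8, 2,3-bis[(6S)-6,10-dimethyl-4-oxoundeca-2,9-dien-2-yl]-1,4-bis(triethylsilyloxy)buta-1,3-diene F7, whose methanolysis rejoins the route at 9.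

Step 3. What may go wrong: the dialdehyde may oligomerise or stay hydrated during hot hydrolysis and distillation, giving wet or polymeric material that spoils the silylation.

Fallback, setting out from 5 and coming back at 6: 5 is hydrolysed in warm aqueous NaHSO3 so that the dialdehyde is trapped as it forms as its crystalline bis(bisulfite) adduct, disodium 1,4-dihydroxybutane-1,4-disulfonate F8. This is filtered, purified and stored as a solid. Succinaldehyde 6 is released just before use with aqueous Na2CO3 into CH2Cl2 and dried, which avoids distilling the free dialdehyde.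

Further compounds
F1 | step 5 | (6S)-1-(1,3-dioxolan-2-yl)-2,6,10-trimethylundeca-2,9-dien-4-one (E/Z mixture) | CC(C)=CCC[C@H](C)CC(=O)C=C(C)CC1OCCO1
F2 | step 5 | (7S)-3,7,11-trimethyl-5-oxododeca-3,10-dienal | CC(C)=CCC[C@H](C)CC(=O)C=C(C)CC=O
F3 | step 5 | (S)-curcuphenol, 5-methyl-2-[(2S)-6-methylhept-5-en-2-yl]phenol | CC(C)=CCC[C@H](C)c1ccc(C)cc1O
F4 | step 5 | 4-iodo-5-methyl-2-[(2S)-6-methylhept-5-en-2-yl]phenol | CC(C)=CCC[C@H](C)c1cc(I)c(C)cc1O
F5 | step 5 | 5-methyl-2-[(2S)-6-methylhept-5-en-2-yl]-4-(4,4,5,5-tetramethyl-1,3,2-dioxaborolan-2-yl)phenol | CC(C)=CCC[C@H](C)c1cc(B2OC(C)(C)C(C)(C)O2)c(C)cc1O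
F6 | step 4 | (1E,3E)-1,4-bis(triethylsilyloxy)buta-1,3-diene | CC[Si](CC)(CC)O/C=C/C=C/O[Si](CC)(CC)CC
F7 | step 4 | 2,3-bis[(6S)-6,10-dimethyl-4-oxoundeca-2,9-dien-2-yl]-1,4-bis(triethylsilyloxy)buta-1,3-diene | CC[Si](CC)(CC)OC=C(C(C)=CC(=O)C[C@@H](C)CCC=C(C)C)C(=CO[Si](CC)(CC)CC)C(C)=CC(=O)C[C@@H](C)CCC=C(C)C
F8 | step 3 | disodium 1,4-dihydroxybutane-1,4-disulfonate (succinaldehyde bis(bisulfite) adduct, stereoisomer mixture) | [Na+].[Na+].OC(CCC(O)S(=O)(=O)[O-])S(=O)(=O)[O-]
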